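The vessel is closed and stirred, and this is what goes into it, what can happen there and what is asked.

starting complex 20 mM; incoming ligand 20.0 mM; scavenger 10.0 mM; time 50 min

    leaving ligand + complex with two exchanged → side product (k1 = 0.140 L mol⁻¹ s⁻¹)
    scavenger + leaving ligand → scavenged by-product (k2 = 1.34 L mol⁻¹ s⁻¹)
    leaving ligand + incoming ligand ⇌ idle adduct, settled at all times (K3 = 19.6 L mol⁻¹)
    complex with one exchanged + incoming ligand ⇌ leaving ligand + complex with two exchanged (K4 = 26.4, k4 = 0.0309 L mol⁻¹ s⁻¹)
    leaving ligand → by-product carried off (k5 = 0.00415 s⁻¹)
    starting complex + incoming ligand ⇌ leaving ligand + complex with one exchanged (K6 = 0.118, k6 = 0.160 L mol⁻¹ s⁻¹)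

- part of the starting complex that has reacted at 50 min
- share of the unused incoming ligand that is free and not bound as idle adduct, at 50 min

Left to itself, the first exchange stops early: with equal charges and an equilibrium constant of 0.118, taken by itself, it balances at 25.6% reacted. The bench rule says to take a product away and the balance follows. The exchange should then run until incoming ligand is used up, which at this ratio of charges points to 100% if each starting complex takes a single one.

But how fast that rule acts depends on whether a freed leaving ligand is removed or returns. In the fresh flask, scavenger and carry-off together remove it with a pseudo-first-order constant of 0.0175 s⁻¹. Return grows with c(complex with one exchanged), through the reverse of the first exchange, whose constant is 1.36 L mol⁻¹ s⁻¹. The two run equally fast at 12.9 mM, and this c(complex with one exchanged) is the break-even level. It lies below the charge of 20 mM, and as scavenger is consumed it sinks toward 3.06 mM, the value for carry-off by itself. Above the level return is faster than removal, as it is at a c(complex with one exchanged) equal to the charge, but removal still pulls, so I expect the exchange to slow there and not to stop, and I commit to c between those two percentages.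

The free share of unused incoming ligand is one over one plus 19.6 L mol⁻¹ times c(leaving ligand), so I expect it close to complete while c(leaving ligand) is small against 51.0 mM, a value above the whole incoming charge.

The forecast is sharper than my range. Holding free leaving ligand quasi-steady, it reports “I stepped this by hand, coarsely”, and gives 67% and 99.7%.

The flask gives 64.8% and 99.6%, within the forecast's margins. At 50.0 min this flask holds 8.51 mM of complex with one exchanged, above a break-even level that stands at 3.91 mM with the scavenger then left. The neighbour flask with 40 mM of scavenger holds 11.9 mM at that time, below its level of 25.5 mM, and has reacted to 77.5%.

All constants are assumed; the result is computed.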